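| flask | Z | G | remark | time |
|---|---|---|---|---|
| blue | 0.035 M (fed, over 40 s) | 0.0175 M | the very flask that is asked about, followed so far |  |
| ochre | 0.018 M (fed, over 40 s) | 0.0175 M | run made earlier |  |
| flask | 0.035 M (fed, over 40 s) | 0.0175 M |  | 15 min |

| run | time / min | X / % | L / % |
|---|---|---|---|
| blue | 0.333 | 1 | 4 |
| blue | 0.667 | 8 | 1 |
| blue | 1.33 | 24 | 6 |
| blue | 2.50 | 33 | 9 |
| blue | 5.00 | 42 | 8 |
| ochre | 1.33 | 23 | 9 |
| ochre | 4.00 | 42 | 12 |
| ochre | 8.00 | 45 | 14 |
| ochre | 10.0 | 46 | 12 |
| ochre | 15.0 | 44 | 14 |

(scatter of a reading: 2 percentage points)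

- what was read earlier has a scatter of 2 percentage points, one standard deviation
- on the list of suspects stand: Z -> X; Z + G -> L; Z -> J
- percentages count the whole charge, also what has not yet gone in

- concentration of X at 15 min, in M
- concentration of L at 15 min, in M
- concentration of J at 15 min, in M

Start from the time of reading, 15 min, and ask whether Z still matters then: the ochre run reads X at 45% after 8.00 min and 44% after 15.0 min, flat within the scatter, and 1.33 min gives X of 24% in the blue run against 23% in the ochre run at 1.94 times the charge, so expect the blue flask to be over by 15 min and ask how its charge has divided.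

Take the last 3 ochre readings, which give L/X = 0.296 and, with J by difference, J/X = 0.926. The suspect paths to X and J hold no G, so carry J/X over unchanged, but the path to L takes G, so divide L/X by the mean [G], halfway down to what L has consumed, 0.0163 M. This gives S = 18.2 M⁻¹, the L made per X made per unit of mean [G], a selectivity factor.

Then ask what the larger blue charge does to G: at the ochre share of L, mean [G] falls to 0.0152 M, so L/X becomes 0.276, and my reckoning gives X 0.0159 M, L 0.00438 M and J 0.0147 M.

The forecast gives X 0.0156 M, L 0.004 M and J 0.0152 M, with “the remaining ~42% is presumably J”; my X and L stand higher and my J lower.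

The flask gives X 0.0164 M, L 0.00427 M and J 0.0143 M, with Z down to 0.0068% of its charge at 15.0 min and G at 76% of its own.

Z → X (k = 0.00518 s⁻¹); Z + G → L (k = 0.0883 M⁻¹ s⁻¹); Z → J (k = 0.00453 s⁻¹) Halfway between its charge and that end, [G] stands at 0.0154 M, where S gives L/X = 0.279 against the flask's 0.260. In the neighbour flask charged with 0.011 M of G, which ends at 74.6% of that charge, S gives L/X = 0.175, so beside its X of 0.0172 M expect L of 0.00301 M, and that flask holds 0.00279 M.

The numbers in the tables come from a simulation for substances that don't exist; scatter was added.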